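**Plan**

- Cuts: first the N1–C5 bond of the pyrrole (the C2=C3 double bond returning to a C3 carbinol), then C3–C4 (carbinol carbon to alkyne carbon), then C5–C1′ (alkyne carbon to the nonadecyl chain). The formyl group travels as a silyl-protected CH2OH.
- Enabling feature: the formyl carbon, C2 and C3 are the three carbons of serine (O–CH2–CH(N1)–CH(OH)) and C4/C5 are an alkyne. N1 therefore sits 1,4 to C5 across C2–C3–C4≡C5, and the C3 hydroxyl is the water lost on aromatisation.
- Forward: acetylene is alkylated with the C19 bromide and the C21 alkynide is joined to the serine-derived aldehyde. N–H and the primary OH are unmasked and the latter silylated. The pyrrole, the only ring, then forms by 5-endo-dig N1→C5 closure with dehydration; desilylation, oxidation and Boc removal finish.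
- Stereochemistry: the target is achiral. The (S) centre from L-serine and the carbinol centre from the Felkin–Anh addition are both erased when the ring aromatises.

Key step: step 5

Assumption: the target SMILES has no stereogenic element, so the single-enantiomer requirement is met by the achiral structure. Intermediates 6–8 are drawn as the anti epimer expected to predominate, and the syn carbinol epimer is carried along because step 5 destroys both centres.

**Route**

Step 1
Reactants: 1 1-bromononadecane; 2 lithium acetylide–ethylenediamine complex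
Product: 3 henicos-1-yne
Conditions: 2 (1.5 equiv), DMSO/THF, 10 °C → rt
Reagents that add atoms: none
Why: SN2 alkylation of lithium acetylide by a primary bromide in DMSO is the standard entry to terminal alkynes, with excess acetylide suppressing double alkylation and THF keeping the waxy bromide in solution.

Step 2
Reactants: 3 henicos-1-yne; 4 tert-butyl (S)-4-formyl-2,2-dimethyl-1,3-oxazolidine-3-carboxylate
Product: 6 tert-butyl (4S)-4-[(1R)-1-hydroxydocos-2-yn-1-yl]-2,2-dimethyl-1,3-oxazolidine-3-carboxylate, via lithium henicos-1-yn-1-ide 5 (not isolated)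
Conditions: 3 (1.3 equiv), n-BuLi (1.25 equiv), THF, −20 °C; then 4, −78 → −40 °C; aq NH4Cl
Reagents that add atoms: none
Why: Felkin–Anh 1,2-addition of a lithium alkynide to the configurationally stable serinal acetonide is the classical sphingoid chain extension; attack anti to the ring nitrogen should set the new carbinol centre mainly as (R) (anti adduct) while the (S) centre at C4 is untouched.

Step 3
Reactants: 6 tert-butyl (4S)-4-[(1R)-1-hydroxydocos-2-yn-1-yl]-2,2-dimethyl-1,3-oxazolidine-3-carboxylate
Product: 7 tert-butyl N-[(2S,3R)-1,3-dihydroxytetracos-4-yn-2-yl]carbamate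
Conditions: p-TsOH·H2O (10 mol %), MeOH/THF, rt
Reagents that add atoms: none
Why: Acid-catalysed transacetalisation to methanol opens the N,O-isopropylidene aminal, which is far more labile than the Boc carbamate at room temperature, and catalytic sulfonic acid in methanol does not ionise the propargylic alcohol.

Step 4
Reactants: 7 tert-butyl N-[(2S,3R)-1,3-dihydroxytetracos-4-yn-2-yl]carbamate
Product: 8 tert-butyl N-[(2S,3R)-1-(tert-butyldimethylsilyloxy)-3-hydroxytetracos-4-yn-2-yl]carbamate
Conditions: TBSCl (1.05 equiv), imidazole (2 equiv), CH2Cl2/DMF, 0 °C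
Reagents that add atoms: tert-butyldimethylsilyl chloride (TBSCl), CC(C)(C)[Si](C)(C)Cl
Why: Sterically governed silylation with one equivalent of the bulky chloride should cap the primary hydroxyl well ahead of the secondary propargylic one, which is flanked by the carbamate-bearing carbon and the alkyne.

Step 5
Reactants: 8 tert-butyl N-[(2S,3R)-1-(tert-butyldimethylsilyloxy)-3-hydroxytetracos-4-yn-2-yl]carbamate
Product: 10 tert-butyl 2-[(tert-butyldimethylsilyloxy)methyl]-5-nonadecyl-1H-pyrrole-1-carboxylate, via 3-hydroxy-2,3-dihydropyrrole carbamate 9 (not isolated)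
Conditions: Ph3PAuNTf2 (2 mol %), 4 Å MS, toluene, rt
Reagents that add atoms: none
Why: Cationic gold(I) binds the C4≡C5 triple bond of 8 and the carbamate N–H nitrogen adds anti to gold at the distal carbon C5; protodeauration releases the 3-hydroxy-2,3-dihydropyrrole 9, which loses water across C2–C3 to give the aromatic N-Boc pyrrole 10. The closest known reaction type is the gold(I)- or silver(I)-catalysed cyclodehydration of N-Boc or N-sulfonyl 1-amino-3-alkyn-2-ols to pyrroles, of which 8 is a direct member. The single ring, the pyrrole, closes by 5-endo-dig attack of N1 on C5. No stereocentre is created, and the two centres inherited from serine and from step 2 are both erased on aromatisation, so the carbinol epimers converge on one product. The step needs nitrogen attack at C5 to beat 5-exo or 6-endo attack by the C1 oxygen, 6-exo attack by the Boc carbonyl oxygen and Meyer–Schuster rearrangement; the C1 oxygen is capped as its TBS ether, the 1,4 spacing of N1 and C5 on an internal alkyne favours the endo nitrogen closure typical of this substrate class, and irreversible aromatisation drains the cyclised material. Molecular sieves take up the water formed so that neither the silyl ether nor the catalyst meets adventitious acid.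

Step 6
Reactants: 10 tert-butyl 2-[(tert-butyldimethylsilyloxy)methyl]-5-nonadecyl-1H-pyrrole-1-carboxylate
Product: 11 tert-butyl 2-(hydroxymethyl)-5-nonadecyl-1H-pyrrole-1-carboxylate
Conditions: TBAF (1.2 equiv), AcOH (1.2 equiv), THF, 0 °C → rt
Reagents that add atoms: none
Why: Fluoride-driven Si–O cleavage frees the primary alcohol, and the acetic acid buffer keeps the liberated oxygen protonated so that it should not attack the neighbouring N-Boc carbonyl.

Step 7
Reactants: 11 tert-butyl 2-(hydroxymethyl)-5-nonadecyl-1H-pyrrole-1-carboxylate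
Product: 12 tert-butyl 2-formyl-5-nonadecyl-1H-pyrrole-1-carboxylate
Conditions: activated MnO2 (15 equiv), CH2Cl2, rt
Reagents that add atoms: none
Why: Manganese dioxide selectively oxidises heterobenzylic carbinols such as pyrrol-2-ylmethanols to aldehydes without over-oxidation, and the N-Boc group shields the ring from oxidative degradation.

Step 8
Reactants: 12 tert-butyl 2-formyl-5-nonadecyl-1H-pyrrole-1-carboxylate
Product: 13 5-nonadecyl-1H-pyrrole-2-carbaldehyde
Conditions: K2CO3 (0.2 equiv), MeOH/THF, rt
Reagents that add atoms: none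
Why: The carbamate on a 2-formylpyrrole nitrogen is an activated acyl-azole, so base-catalysed methanolysis (transacylation to methanol) should expel the stabilised pyrrolide under conditions that leave the aldehyde and the alkyl chain alone.

**Compound list**

1 | 1-bromononadecane | CCCCCCCCCCCCCCCCCCCBr | starting material
2 | lithium acetylide–ethylenediamine complex | [Li]C#C.NCCN | starting material
3 | henicos-1-yne | CCCCCCCCCCCCCCCCCCCC#C | intermediate
4 | tert-butyl (S)-4-formyl-2,2-dimethyl-1,3-oxazolidine-3-carboxylate ((S)-Garner aldehyde) | CC1(C)OC[C@@H](C=O)N1C(=O)OC(C)(C)C | starting material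
5 | lithium henicos-1-yn-1-ide (formed in the flask) | CCCCCCCCCCCCCCCCCCCC#C[Li] | intermediate
6 | tert-butyl (4S)-4-[(1R)-1-hydroxydocos-2-yn-1-yl]-2,2-dimethyl-1,3-oxazolidine-3-carboxylate | CCCCCCCCCCCCCCCCCCCC#C[C@H]([C@@H]1COC(C)(C)N1C(=O)OC(C)(C)C)O | intermediate
7 | tert-butyl N-[(2S,3R)-1,3-dihydroxytetracos-4-yn-2-yl]carbamate | CCCCCCCCCCCCCCCCCCCC#C[C@H]([C@H](CO)NC(=O)OC(C)(C)C)O | intermediate
8 | tert-butyl N-[(2S,3R)-1-(tert-butyldimethylsilyloxy)-3-hydroxytetracos-4-yn-2-yl]carbamate | CCCCCCCCCCCCCCCCCCCC#C[C@H]([C@H](CO[Si](C)(C)C(C)(C)C)NC(=O)OC(C)(C)C)O | intermediate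
9 | tert-butyl (2S,3R)-2-[(tert-butyldimethylsilyloxy)methyl]-3-hydroxy-5-nonadecyl-2,3-dihydro-1H-pyrrole-1-carboxylate (formed in the flask) | CCCCCCCCCCCCCCCCCCCC1=C[C@@H](O)[C@H](CO[Si](C)(C)C(C)(C)C)N1C(=O)OC(C)(C)C | intermediate
10 | tert-butyl 2-[(tert-butyldimethylsilyloxy)methyl]-5-nonadecyl-1H-pyrrole-1-carboxylate | CCCCCCCCCCCCCCCCCCCc1ccc(CO[Si](C)(C)C(C)(C)C)n1C(=O)OC(C)(C)C | intermediate
11 | tert-butyl 2-(hydroxymethyl)-5-nonadecyl-1H-pyrrole-1-carboxylate | CCCCCCCCCCCCCCCCCCCc1ccc(CO)n1C(=O)OC(C)(C)C | intermediate
12 | tert-butyl 2-formyl-5-nonadecyl-1H-pyrrole-1-carboxylate | CCCCCCCCCCCCCCCCCCCc1ccc(C=O)n1C(=O)OC(C)(C)C | intermediate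
13 | 5-nonadecyl-1H-pyrrole-2-carbaldehyde | CCCCCCCCCCCCCCCCCCCc1ccc(C=O)[nH]1 | target

**Step count and risks**

Total steps: 8. Longest linear sequence: 8 steps (1 → 3 → 6 → 7 → 8 → 10 → 11 → 12 → 13); aldehyde 4 enters at step 2.

Steps most likely to fail:

1. Step 5. Attack of the Boc carbonyl oxygen on the activated alkyne (6-exo closure with loss of the tert-butyl group) or Meyer–Schuster rearrangement of the propargylic alcohol could outrun the nitrogen closure. Acid released from the catalyst could also strip the silyl ether. The fallback raises the oxidation level so that the ring closes by conjugate addition instead of hydroamination of an unactivated alkyne. It sets out from 8 and comes back at 10.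
   - Dess–Martin oxidation of the propargylic alcohol of 8 should give the ynone tert-butyl N-[(2S)-1-(tert-butyldimethylsilyloxy)-3-oxotetracos-4-yn-2-yl]carbamate F1.
   - Catalytic Au2O3 or PtCl2 in THF should then induce 5-endo-dig aza-Michael closure of the carbamate nitrogen onto the ynone, forming the same N1–C5 bond. The product is the pyrrolinone tert-butyl (2S)-2-[(tert-butyldimethylsilyloxy)methyl]-5-nonadecyl-3-oxo-2,3-dihydro-1H-pyrrole-1-carboxylate F2.
   - Luche reduction (NaBH4, CeCl3, MeOH, −40 °C) of the ring ketone should give the carbinol tert-butyl (2S,3S)-2-[(tert-butyldimethylsilyloxy)methyl]-3-hydroxy-5-nonadecyl-2,3-dihydro-1H-pyrrole-1-carboxylate F3. The 2,3-cis epimer is expected and its configuration is immaterial.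
   - Brief treatment with PPTS in CH2Cl2 should dehydrate F3 to 10.

2. Step 2. The long-chain lithium alkynide may aggregate or fall out of THF at low temperature, so that addition stalls and the aldehyde is consumed by enolisation on warming. The fallback forms the carbinol with a small, soluble nucleophile and attaches the chain afterwards. It sets out from 4 and comes back at 6, and it also bypasses step 1.
   - Ethynylmagnesium bromide in THF at −78 °C should add to 4 to give the terminal propargylic alcohol tert-butyl (4S)-4-[(1R)-1-hydroxyprop-2-yn-1-yl]-2,2-dimethyl-1,3-oxazolidine-3-carboxylate F4.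
   - Double deprotonation with n-BuLi (2.2 equiv) in THF/DMPU and C-alkylation of the alkynide terminus of the dianion with bromide 1 should deliver 6.

3. Step 6. Carbamate transfer may occur during desilylation: the liberated C1 oxygen attacks the adjacent N-Boc group, leading to Boc migration onto oxygen or closure to a bicyclic oxazolone. The fallback removes the carbamate before the silyl ether. It sets out from 10 and comes back at 13.
   - NaOMe in MeOH/THF should cleave the N-acylpyrrole-type carbamate of 10 to give 2-[(tert-butyldimethylsilyloxy)methyl]-5-nonadecyl-1H-pyrrole F5.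
   - TBAF in THF should then free the acid-sensitive carbinol (5-nonadecyl-1H-pyrrol-2-yl)methanol F6.
   - F6 would be taken on without contact with acid and oxidised directly with activated MnO2 in CH2Cl2 to 13.

**Further compounds**

F1 | step 5 | tert-butyl N-[(2S)-1-(tert-butyldimethylsilyloxy)-3-oxotetracos-4-yn-2-yl]carbamate | CCCCCCCCCCCCCCCCCCCC#CC(=O)[C@H](CO[Si](C)(C)C(C)(C)C)NC(=O)OC(C)(C)C
F2 | step 5 | tert-butyl (2S)-2-[(tert-butyldimethylsilyloxy)methyl]-5-nonadecyl-3-oxo-2,3-dihydro-1H-pyrrole-1-carboxylate | CCCCCCCCCCCCCCCCCCCC1=CC(=O)[C@H](CO[Si](C)(C)C(C)(C)C)N1C(=O)OC(C)(C)C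
F3 | step 5 | tert-butyl (2S,3S)-2-[(tert-butyldimethylsilyloxy)methyl]-3-hydroxy-5-nonadecyl-2,3-dihydro-1H-pyrrole-1-carboxylate | CCCCCCCCCCCCCCCCCCCC1=C[C@H](O)[C@H](CO[Si](C)(C)C(C)(C)C)N1C(=O)OC(C)(C)C
F4 | step 2 | tert-butyl (4S)-4-[(1R)-1-hydroxyprop-2-yn-1-yl]-2,2-dimethyl-1,3-oxazolidine-3-carboxylate | C#C[C@H]([C@@H]1COC(C)(C)N1C(=O)OC(C)(C)C)O
F5 | step 6 | 2-[(tert-butyldimethylsilyloxy)methyl]-5-nonadecyl-1H-pyrrole | CCCCCCCCCCCCCCCCCCCc1ccc(CO[Si](C)(C)C(C)(C)C)[nH]1
F6 | step 6 | (5-nonadecyl-1H-pyrrol-2-yl)methanol | CCCCCCCCCCCCCCCCCCCc1ccc(CO)[nH]1
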